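**Retrosynthetic overview**
1. Rings A and B are bought, ring A as 4-methoxyresorcinol 1 and ring B as 4-hydroxyphenylacetic acid 2; ring C (the pyranone) is the only ring that is built.
2. Ring C: C4–C4a by Friedel–Crafts acylation (deoxybenzoin 3), then C2 from DMF with closure of the O1–C2 bond to glycitein 4; 3 has a single ortho-OH, so the closure is unambiguous.
3. Key C–O disconnection: the C5–H of 4 is oxygenated late, through trifluoroacetates 5 and 6, to give the chelated C5–OH of tectorigenin 7.
4. Last C–O disconnection: 7 and prenyl bromide 8, through dipotassium salt 9, give the 4'-O-prenyl ether of target 10.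

Assumption: target 10 has no stereocentre and no stereogenic double bond, so "single enantiomer" needs no stereocontrol; it is 5,7-dihydroxy-6-methoxy-3-[4-(prenyloxy)phenyl]-4H-chromen-4-one.

**Step 1**
Reactants: 1 4-methoxyresorcinol (4-methoxybenzene-1,3-diol); 2 4-hydroxyphenylacetic acid
Product: 4 glycitein (7-hydroxy-3-(4-hydroxyphenyl)-6-methoxy-4H-chromen-4-one), via deoxybenzoin 3 (not isolated)
Conditions: BF3·Et2O (solvent), N2, 85 °C, 1.5 h; then DMF, MsCl (3 equiv), 50 → 80 °C, 2 h; ice/H2O
Reagents that add atoms: N,N-dimethylformamide (DMF), CN(C)C=O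
Why: Friedel–Crafts acylation occurs at the ring position ortho to one OH and para to the other, and Vilsmeier-type C-formylation of the ketone α-carbon followed by cyclisation of the only ortho-OH with loss of dimethylamine closes ring C (one-pot deoxybenzoin route to isoflavones); no stereocentre is formed.

**Step 2**
Reactants: 4 glycitein
Product: 7 tectorigenin (5,7-dihydroxy-3-(4-hydroxyphenyl)-6-methoxy-4H-chromen-4-one), via glycitein bis(trifluoroacetate) 5 (not isolated), via tectorigenin tris(trifluoroacetate) 6 (not isolated)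
Conditions: TFAA/TFA (1:3), rt, 30 min; then [RuCl2(p-cymene)]2 (5 mol %), PhI(OCOCF3)2 (1.3 equiv), 70 °C, 8 h; then THF/H2O, rt
Reagents that add atoms: [bis(trifluoroacetoxy)iodo]benzene, O=C(OI(OC(=O)C(F)(F)F)c1ccccc1)C(F)(F)F (a trifluoroacetate oxygen becomes the C5 oxygen of 7); trifluoroacetic anhydride, O=C(OC(=O)C(F)(F)F)C(F)(F)F (trifluoroacetyl groups of 5 and 6 only, none left in 7)
Why: Proposed new method: pyranone-carbonyl-directed peri C5–H oxygenation of a 6-alkoxy polyphenolic isoflavone, in which TFAA first masks both phenols as electron-poor trifluoroacetates (5), the C4 carbonyl oxygen binds the divalent ruthenium species Ru(OCOCF3)2(p-cymene), carboxylate-assisted metalation cleaves the only C–H that can give a five-membered ruthenacycle (C5–H, made electron-rich by the adjacent methoxy group), PhI(OCOCF3)2 oxidises the metallacycle to tetravalent ruthenium, C–O reductive elimination gives aryl trifluoroacetate 6, and water then frees the 5-OH; this fixes the 5-OH/6-OMe/7-OH pattern without the 6-methoxy versus 8-methoxy ambiguity of closing a 2,4,6-trihydroxy-3-methoxyphenyl ketone, and the closest known reaction type is the ruthenium-catalysed ketone-directed ortho C–H hydroxylation of aryl ketones with hypervalent iodine oxidants in TFA/TFAA, not shown for a C–H flanked by an alkoxy group in a free-phenol isoflavone.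

**Step 3**
Reactants: 7 tectorigenin; 8 prenyl bromide (1-bromo-3-methylbut-2-ene)
Product: 10 5,7-dihydroxy-6-methoxy-3-{4-[(3-methylbut-2-en-1-yl)oxy]phenyl}-4H-chromen-4-one, via tectorigenin dipotassium salt 9 (not isolated)
Conditions: KOtBu (2.05 equiv), DMF, 0 °C, 20 min; then 8 (1.0 equiv), −20 → 0 °C, 2 h; AcOH (1.1 equiv), H2O
Reagents that add atoms: potassium tert-butoxide, CC(C)(C)[O-].[K+] (potassium of 9 only, none left in 10)
Why: Williamson ether synthesis on the dianion, where the unhindered 4'-phenoxide (not conjugated to the pyranone carbonyl, the more basic one) is much more nucleophilic than the vinylogous-carboxylate 7-phenoxide flanked by the 6-methoxy group, and the chelated 5-OH stays protonated; no stereocentre is formed.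

**Compound list**
1 | 4-methoxyresorcinol (4-methoxybenzene-1,3-diol) | COc1ccc(O)cc1O | starting material
2 | 4-hydroxyphenylacetic acid | O=C(O)Cc1ccc(O)cc1 | starting material
3 | 1-(2,4-dihydroxy-5-methoxyphenyl)-2-(4-hydroxyphenyl)ethan-1-one (deoxybenzoin) | COc1cc(C(=O)Cc2ccc(O)cc2)c(O)cc1O | intermediate
4 | glycitein (7-hydroxy-3-(4-hydroxyphenyl)-6-methoxy-4H-chromen-4-one) | COc1cc2c(=O)c(-c3ccc(O)cc3)coc2cc1O | intermediate
5 | glycitein 7,4'-bis(trifluoroacetate) | COc1cc2c(=O)c(-c3ccc(OC(=O)C(F)(F)F)cc3)coc2cc1OC(=O)C(F)(F)F | intermediate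
6 | tectorigenin 5,7,4'-tris(trifluoroacetate) | COc1c(OC(=O)C(F)(F)F)cc2occ(-c3ccc(OC(=O)C(F)(F)F)cc3)c(=O)c2c1OC(=O)C(F)(F)F | intermediate
7 | tectorigenin (5,7-dihydroxy-3-(4-hydroxyphenyl)-6-methoxy-4H-chromen-4-one) | COc1c(O)cc2occ(-c3ccc(O)cc3)c(=O)c2c1O | intermediate
8 | prenyl bromide (1-bromo-3-methylbut-2-ene) | CC(C)=CCBr | starting material
9 | tectorigenin dipotassium salt (dipotassium 7,4'-diphenoxide) | COc1c([O-])cc2occ(-c3ccc([O-])cc3)c(=O)c2c1O.[K+].[K+] | intermediate
10 | 5,7-dihydroxy-6-methoxy-3-{4-[(3-methylbut-2-en-1-yl)oxy]phenyl}-4H-chromen-4-one | COc1c(O)cc2occ(-c3ccc(OCC=C(C)C)cc3)c(=O)c2c1O | target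

**Totals**
Total step count: 3. Longest linear sequence: 3 steps (1 or 2 → 4 → 7 → 10).

**Steps most likely to fail, with fallbacks**

Step 2 (the proposed new C5–H oxygenation). Ruthenation next to the methoxy group may be too slow, or ring A may be over-oxidised. The fallback uses known chemistry only and brings the 5-oxygen in with ring A instead of installing it late. It sets out from 2. Friedel–Crafts acylation of purchased 2-methoxybenzene-1,3,5-triol F1 with 2 in BF3·Et2O (the two free ring positions of F1 are equivalent) gives 2-(4-hydroxyphenyl)-1-(2,4,6-trihydroxy-3-methoxyphenyl)ethan-1-one F2. Formylative closure (DMF, MsCl, BF3·Et2O) gives 7 together with its ring-closure isomer ψ-tectorigenin (5,7-dihydroxy-3-(4-hydroxyphenyl)-8-methoxy-4H-chromen-4-one) F3, because either ortho-hydroxyl can close. Warming the mixture in dilute aqueous Na2CO3 at 60 °C opens and recloses the pyranone (Wessely–Moser-type ring isomerisation). To the best of my recollection this drains the 8-methoxy isomer into the 6-methoxy isomer; any F3 left is removed by crystallisation. The route is rejoined at 7.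

Step 3 (site-selective prenylation). The dianion may give 7-O-prenyl or bis-prenyl ethers. The fallback sets out from 7 and masks the most acidic hydroxyl first. PivCl (1.05 equiv) with Et3N in acetone at 0 °C acylates the 7-OH to give 7-O-pivaloyltectorigenin F4. Mitsunobu etherification of the 4'-OH with 3-methylbut-2-en-1-ol F5 (PPh3, DIAD, THF, 0 °C; the chelated 5-OH does not react) gives the 7-O-pivaloyl derivative F6 of the target. K2CO3 in MeOH at rt removes the pivalate without touching the prenyl ether, and the route is rejoined at 10.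

Step 1 (one-pot acylation and closure). Acylation in hot BF3·Et2O may give regioisomers or tar from the oxidation-prone 1, or the closure may stall at boron chelates. The fallback sets out from 1 and isolates the ketone. Houben–Hoesch acylation of 1 with 4-hydroxyphenylacetonitrile F7 (ZnCl2, HCl gas, Et2O, 0 °C) precipitates 1-(2,4-dihydroxy-5-methoxyphenyl)-2-(4-hydroxyphenyl)ethan-1-iminium chloride F8, which hot water hydrolyses to 3. Recrystallised 3 rejoins the route at 3 and is closed to 4 with DMF and MsCl in BF3·Et2O as in the second half of step 1.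

**Further compounds**
F1 | step 2 | 2-methoxybenzene-1,3,5-triol | COc1c(O)cc(O)cc1O
F2 | step 2 | 2-(4-hydroxyphenyl)-1-(2,4,6-trihydroxy-3-methoxyphenyl)ethan-1-one | COc1c(O)cc(O)c(C(=O)Cc2ccc(O)cc2)c1O
F3 | step 2 | ψ-tectorigenin (5,7-dihydroxy-3-(4-hydroxyphenyl)-8-methoxy-4H-chromen-4-one) | COc1c(O)cc(O)c2c(=O)c(-c3ccc(O)cc3)coc12
F4 | step 3 | 7-O-pivaloyltectorigenin | COc1c(OC(=O)C(C)(C)C)cc2occ(-c3ccc(O)cc3)c(=O)c2c1O
F5 | step 3 | 3-methylbut-2-en-1-ol | CC(C)=CCO
F6 | step 3 | 7-O-pivaloyl derivative of the target | COc1c(OC(=O)C(C)(C)C)cc2occ(-c3ccc(OCC=C(C)C)cc3)c(=O)c2c1O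
F7 | step 1 | 4-hydroxyphenylacetonitrile | N#CCc1ccc(O)cc1
F8 | step 1 | 1-(2,4-dihydroxy-5-methoxyphenyl)-2-(4-hydroxyphenyl)ethan-1-iminium chloride | COc1cc(C(=[NH2+])Cc2ccc(O)cc2)c(O)cc1O.[Cl-]
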